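**Retrosynthetic overview**
- Feature: in ring B (C5–C10) the methylene C9 lies between the quaternary C10 and the C8 carbonyl. Removing C9 contracts ring B to a cyclopentanone whose carbonyl C8 is bonded directly to C10. This is the 4,7a-dimethyl hydrindenedione, which already holds ring A, the angular methyl, the C4 methyl and the C3 carbonyl.
- Ring order: ring A is closed first, onto the five-membered forerunner of ring B, by an amino-acid-mediated aldol annulation that sets C10. Ring B then grows to six members by inserting C9 from CH2Br2 (bonds C8–C9 and C9–C10), with the C3 enone masked as a dithiane.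
- The C3 enone becomes the C3=C4 alkene with 5β-H (cis-decalin) by reduction of its tosylhydrazone and allylic diazene shift. C7 receives its three carbons from acetone.
- Late disconnections: C4 acetate and C3 angelate from the 3α,4α-diol, which comes from a Prévost–Woodward cis-hydroxylation on the concave α face. C7 is set last, by equilibration next to C8.

Key step: step 4

Remark: eudesmane numbering is used for all bicyclic compounds, including the hydrindanes (which lack C9), and β means the face of the C10 methyl. The target is read as 3α-OAng, 4α-OAc, 4β-Me, 5β-H, 7β-iPr, i.e. (3R,4S,5S,7R,10R).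

**Step 1**
Reactants: 1 2-methylcyclopentane-1,3-dione; 2 ethyl vinyl ketone
Product: 3 2-methyl-2-(3-oxopentyl)cyclopentane-1,3-dione
Conditions: AcOH (cat.), H2O, 75 °C
Reagents that add atoms: none
Why: Michael addition of the acidic cyclic 1,3-dione to the unhindered enone stops at the monoadduct because the attacking carbon becomes quaternary, and no stereocentre arises since 3 keeps a mirror plane.

**Step 2**
Reactants: 3 2-methyl-2-(3-oxopentyl)cyclopentane-1,3-dione
Product: 5 (S)-4,7a-dimethyl-2,3,7,7a-tetrahydro-1H-indene-1,5(6H)-dione, via cis-ketol 4 (not isolated)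
Conditions: L-phenylalanine (1 equiv), (+)-camphor-10-sulfonic acid (0.5 equiv), DMF, 30 → 70 °C; recrystallisation
Reagents that add atoms: none
Why: In this Hajos–Parrish–Eder–Sauer–Wiechert aldol condensation the side-chain enamine, guided by the carboxylic acid of the (S)-amino acid, attacks one of the two enantiotopic ring carbonyls and fixes C10 as S (β-methyl), the acid then dehydrates ketol 4, and a primary amino acid is chosen because the ethyl ketone must pass through a trisubstituted enamine that proline forms poorly.

**Step 3**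
Reactants: 5 (S)-4,7a-dimethyl-2,3,7,7a-tetrahydro-1H-indene-1,5(6H)-dione
Product: 6 C3 1,3-dithiane of 5 (C8 ketone free and C4=C5 retained)
Conditions: HS(CH2)3SH (1.05 equiv), p-TsOH·H2O (cat.), AcOH, rt
Reagents that add atoms: propane-1,3-dithiol, SCCCS
Why: Acid-catalysed dithioketalisation picks the enone carbonyl, whose allyl-stabilised thionium ion forms readily, over the neopentyl-type C8 cyclopentanone, as is established for bicyclic enediones of this family, and it leaves the double bond in place.

**Step 4**
Reactants: 6 C3 1,3-dithiane of 5; 7 dibromomethane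
Product: 11 C3 1,3-dithiane of (10R)-7-desisopropyl-eudesm-4-ene-3,8-dione, via lithium dibromomethyl alkoxide 8 (not isolated), via β-oxido carbenoid 9 (not isolated), via lithium enolate 10 (not isolated)
Conditions: 7 (2 equiv), LDA (2 equiv), THF, −78 °C; then n-BuLi (4 equiv), −78 → 0 °C; aq NH4Cl
Reagents that add atoms: dibromomethane 7, BrCBr
Why: Dibromomethyllithium adds to the only free carbonyl, C8, and forms C8–C9; bromine–lithium exchange on alkoxide 8 gives carbenoid 9, in which the alkoxide pushes a ring bond onto the carbenoid carbon as bromide leaves, so that C10 moves from C8 to C9 (new bond C9–C10) and enolate 10 of the six-membered ketone results. The closest known reaction type is the β-oxido carbenoid one-carbon ring enlargement of cycloalkanones, in which α-alkylated ketones shift their more substituted α-carbon. Ring B is closed not by a cyclisation but by this 1,2-shift, which widens the cyclopentanone C5–C6–C7–C8–C10 to the cyclohexanone C5–C6–C7–C8–C9–C10. No stereocentre is created: C10 keeps its three other bonds and migrates with retention, and the transient centres at C8 and C9 vanish in the enolate. The step needs C10 rather than the C7 methylene to migrate, which the fully substituted, more electron-rich C10 and the release of crowding next to the carbinol carbon should secure, and it needs a single electrophilic site, which the dithiane secures by taking the enone carbonyl and its acidic C2 and C6 hydrogens out of play. Low temperature keeps alkoxide 8 from closing to a bromo-epoxide before the exchange.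

**Step 5**
Reactants: 11 C3 1,3-dithiane of (10R)-7-desisopropyl-eudesm-4-ene-3,8-dione
Product: 12 (10R)-7-desisopropyl-eudesm-4-ene-3,8-dione
Conditions: MeI (excess), CaCO3, MeCN/H2O, 55 °C
Reagents that add atoms: water, O
Why: In this alkylative dithiane hydrolysis S-methylation turns sulfur into a leaving group, water traps the allylic thionium ion, and the neutral buffer leaves the C8 ketone and C10 untouched.

**Step 6**
Reactants: 12 (10R)-7-desisopropyl-eudesm-4-ene-3,8-dione
Product: 13 C8 ethylene ketal of 12
Conditions: TMSOCH2CH2OTMS (1.1 equiv), TMSOTf (cat.), CH2Cl2, −78 °C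
Reagents that add atoms: 1,2-bis(trimethylsilyloxy)ethane, C[Si](C)(C)OCCO[Si](C)(C)C
Why: Aprotic ketalisation with the bis-silyl ether of glycol under silyl triflate catalysis is known to take saturated ketones in the presence of conjugated enones without moving the double bond, and C8 is also the less hindered carbonyl.

**Step 7**
Reactants: 13 C8 ethylene ketal of 12
Product: 14 C3 tosylhydrazone of 13
Conditions: TsNHNH2 (1.1 equiv), EtOH, 60 °C
Reagents that add atoms: p-toluenesulfonohydrazide, Cc1ccc(cc1)S(=O)(=O)NN
Why: This is a plain hydrazone condensation at the only free carbonyl, run without added acid so that the dioxolane stays on.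

**Step 8**
Reactants: 14 C3 tosylhydrazone of 13
Product: 17 (5S,10R)-7-desisopropyl-eudesm-3-en-8-one (cis-fused 5β-H), via allylic diazene 15 (not isolated), via ketal alkene 16 (not isolated)
Conditions: catecholborane, CHCl3, −10 °C; NaOAc·3H2O, reflux; then 1 M HCl, THF, rt
Reagents that add atoms: water, O
Why: In this reductive transposition of an enone tosylhydrazone (allylic diazene rearrangement) the borane delivers hydride axially to the α face of C3, away from the angular methyl, acetate-induced loss of sulfinate gives the 3β-diazene 15, and its retro-ene loss of N2 passes hydrogen suprafacially to the β face of C5, which sets 5β-H cis to the C10 methyl and places the alkene at C3=C4, the course known for steroidal 4-en-3-ones, after which dilute acid frees C8.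

**Step 9**
Reactants: 17 (5S,10R)-7-desisopropyl-eudesm-3-en-8-one; 18 acetone
Product: 21 11-hydroxy-5βH-eudesm-3-en-8-one (C7 epimers), via lithium enolate 19 (not isolated), via chlorozinc enolate 20 (not isolated)
Conditions: LDA, THF, −78 °C; ZnCl2, −78 °C; 18, −78 → −40 °C; aq NH4Cl
Reagents that add atoms: acetone 18, CC(C)=O
Why: In this directed aldol addition LDA removes the accessible C7 proton rather than a neopentyl C9 proton, the zinc enolate adds to acetone with little proton transfer or retro-aldol loss, and the C7 centre formed here is erased in step 10.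

**Step 10**
Reactants: 21 11-hydroxy-5βH-eudesm-3-en-8-one
Product: 23 (5S,10R)-eudesma-3,7(11)-dien-8-one (cis-fused), via tertiary mesylate 22 (not isolated)
Conditions: MsCl, Et3N (excess), CH2Cl2, 0 °C → rt; then DBU (cat.), rt
Reagents that add atoms: none
Why: Mesylation followed by E1cB-type elimination gives the conjugated tetrasubstituted enone, DBU draws any isopropenyl isomer into conjugation, and the basic medium does not move the C3=C4 bond.

**Step 11**
Reactants: 23 (5S,10R)-eudesma-3,7(11)-dien-8-one
Product: 26 3α-acetoxy-4α-hydroxy-5βH-eudesm-7(11)-en-8-one, via iodo acetate 24 (not isolated), via acetoxonium ion 25 (not isolated)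
Conditions: I2 (1.05 equiv), AgOAc (2.2 equiv), AcOH, rt; then H2O, 90 °C
Reagents that add atoms: silver acetate, CC(=O)[O-].[Ag+]; water, O
Why: In this Prévost–Woodward cis-hydroxylation the iodonium ion forms on the open convex β face of the electron-rich C3=C4 bond (the enone alkene is inert), acetate opens it at C4 from the α face in the Markovnikov and trans-diaxial sense, and displacement of the 3β-iodide by that acetate followed by hydrolysis of ion 25 places both oxygens on the concave α face (3R, 4S, methyl β), the face osmylation would avoid, while any 4-acetate regioisomer converges in step 13.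

**Step 12**
Reactants: 26 3α-acetoxy-4α-hydroxy-5βH-eudesm-7(11)-en-8-one
Product: 27 3α-acetoxy-4α-hydroxy-5βH-eudesman-8-one (C7 epimers)
Conditions: H2 (1 atm), Pd/C, EtOAc, rt
Reagents that add atoms: none
Why: Heterogeneous hydrogenation reduces the pulegone-type exocyclic enone, the only C=C bond left, and needs no facial control because C7 stays epimerisable.

**Step 13**
Reactants: 27 3α-acetoxy-4α-hydroxy-5βH-eudesman-8-one
Product: 28 (3R,4S,5S,7R,10R)-3α,4α-dihydroxy-5βH-eudesman-8-one
Conditions: NaOMe (cat.), MeOH, 40 °C
Reagents that add atoms: none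
Why: Zemplén-type transesterification removes the acetate while the same methoxide equilibrates C7 through the C8 enolate, and because the 4β-methyl would clash with the C10 methyl in the alternative chair–chair form, the decalin is held in the form where only the 7β-isopropyl group (7R) is equatorial.

**Step 14**
Reactants: 28 (3R,4S,5S,7R,10R)-3α,4α-dihydroxy-5βH-eudesman-8-one; 29 angelic acid
Product: 31 3α-angeloyloxy-4α-hydroxy-5βH-eudesman-8-one, via mixed anhydride 30 (not isolated)
Conditions: 29, 2,4,6-trichlorobenzoyl chloride, Et3N, toluene, rt; then 28, 80 °C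
Reagents that add atoms: angelic acid 29, C/C=C(/C)C(=O)O
Why: Yamaguchi-type mixed-anhydride esterification, run without a nucleophilic catalyst so that the Z-alkene does not drift to the tiglate, acylates the equatorial secondary 3α-hydroxyl and leaves the axial tertiary 4α-hydroxyl alone.

**Step 15**
Reactants: 31 3α-angeloyloxy-4α-hydroxy-5βH-eudesman-8-one; 32 acetic anhydride
Product: 33 CNP0322180.1 (3α-angeloyloxy-4α-acetoxy-5βH-eudesman-8-one)
Conditions: 32 (excess), Sc(OTf)3 (cat.), MeCN, −20 → 0 °C
Reagents that add atoms: acetic anhydride 32, CC(=O)OC(C)=O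
Why: Lewis-acid-catalysed acetylation with Sc(OTf)3 is a known way to esterify tertiary alcohols at low temperature, where base-promoted migration of the angeloyl group, ionisation at C4 (disfavoured by the adjacent ester) and Z to E isomerisation should all be slow.

**Compound list**
1 | 2-methylcyclopentane-1,3-dione | CC1C(=O)CCC1=O | starting material
2 | ethyl vinyl ketone | CCC(=O)C=C | starting material
3 | 2-methyl-2-(3-oxopentyl)cyclopentane-1,3-dione | CCC(=O)CCC1(C)C(=O)CCC1=O | intermediate
4 | (3aS,7aS)-3a-hydroxy-4,7a-dimethylhexahydroindane-1,5-dione, cis-ketol, C4 epimers | O=C1CC[C@]2(C)C(=O)CC[C@]2(O)C1C | intermediate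
5 | (S)-4,7a-dimethyl-2,3,7,7a-tetrahydro-1H-indene-1,5(6H)-dione | O=C1CC[C@]2(C)C(=O)CCC2=C1C | intermediate
6 | C3 1,3-dithiane of 5 | S1CCCSC12CC[C@]3(C)C(=O)CCC3=C2C | intermediate
7 | dibromomethane | BrCBr | starting material
8 | lithium alkoxide of the C8 dibromomethyl carbinol (C8 configuration without consequence) | S1CCCSC12CC[C@]3(C)C([O-])(C(Br)Br)CCC3=C2C.[Li+] | intermediate
9 | β-oxido carbenoid (C9 bears Li and Br) | S1CCCSC12CC[C@]3(C)C([O-])(C([Li])Br)CCC3=C2C.[Li+] | intermediate
10 | lithium C8=C9 enolate of 11 | S1CCCSC12CC[C@]3(C)C=C([O-])CCC3=C2C.[Li+] | intermediate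
11 | C3 1,3-dithiane of (10R)-7-desisopropyl-eudesm-4-ene-3,8-dione | S1CCCSC12CC[C@]3(C)CC(=O)CCC3=C2C | intermediate
12 | (10R)-7-desisopropyl-eudesm-4-ene-3,8-dione | O=C1CC[C@]2(C)CC(=O)CCC2=C1C | intermediate
13 | C8 ethylene ketal of 12 | O=C1CC[C@]2(C)CC3(OCCO3)CCC2=C1C | intermediate
14 | C3 tosylhydrazone of 13 (C=N geometry not defined) | Cc1ccc(cc1)S(=O)(=O)NN=C1CC[C@]2(C)CC3(OCCO3)CCC2=C1C | intermediate
15 | 3β-allylic diazene | N=N[C@H]1CC[C@]2(C)CC3(OCCO3)CCC2=C1C | intermediate
16 | C8 ethylene ketal of 17 | CC1=CCC[C@]2(C)CC3(OCCO3)CC[C@H]12 | intermediate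
17 | (5S,10R)-7-desisopropyl-eudesm-3-en-8-one, cis-fused | CC1=CCC[C@]2(C)CC(=O)CC[C@H]12 | intermediate
18 | acetone | CC(C)=O | starting material
19 | lithium C7=C8 enolate of 17 | CC1=CCC[C@]2(C)CC([O-])=CC[C@H]12.[Li+] | intermediate
20 | chlorozinc C7=C8 enolate of 17 | CC1=CCC[C@]2(C)CC(O[Zn]Cl)=CC[C@H]12 | intermediate
21 | 11-hydroxy-5βH-eudesm-3-en-8-one, C7 epimers | CC1=CCC[C@]2(C)CC(=O)C(C(C)(C)O)C[C@H]12 | intermediate
22 | C11 mesylate of 21 | CC1=CCC[C@]2(C)CC(=O)C(C(C)(C)OS(C)(=O)=O)C[C@H]12 | intermediate
23 | (5S,10R)-eudesma-3,7(11)-dien-8-one, cis-fused | CC1=CCC[C@]2(C)CC(=O)C(=C(C)C)C[C@H]12 | intermediate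
24 | 3β-iodo-4α-acetoxy-5βH-eudesm-7(11)-en-8-one | I[C@H]1CC[C@]2(C)CC(=O)C(=C(C)C)C[C@@H]2[C@]1(C)OC(C)=O | intermediate
25 | 3α,4α-acetoxonium ion (acetate salt) | O1[C@@H]2CC[C@]3(C)CC(=O)C(=C(C)C)C[C@@H]3[C@]2(C)[O+]=C1C.CC(=O)[O-] | intermediate
26 | 3α-acetoxy-4α-hydroxy-5βH-eudesm-7(11)-en-8-one | CC(=O)O[C@@H]1CC[C@]2(C)CC(=O)C(=C(C)C)C[C@@H]2[C@]1(C)O | intermediate
27 | 3α-acetoxy-4α-hydroxy-5βH-eudesman-8-one, C7 epimers | CC(=O)O[C@@H]1CC[C@]2(C)CC(=O)C(C(C)C)C[C@@H]2[C@]1(C)O | intermediate
28 | (3R,4S,5S,7R,10R)-3α,4α-dihydroxy-5βH-eudesman-8-one | O[C@@H]1CC[C@]2(C)CC(=O)[C@@H](C(C)C)C[C@@H]2[C@]1(C)O | intermediate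
29 | angelic acid, (Z)-2-methylbut-2-enoic acid | C/C=C(/C)C(=O)O | starting material
30 | angelic 2,4,6-trichlorobenzoic anhydride | C/C=C(/C)C(=O)OC(=O)c1c(Cl)cc(Cl)cc1Cl | intermediate
31 | 3α-angeloyloxy-4α-hydroxy-5βH-eudesman-8-one | C/C=C(/C)C(=O)O[C@@H]1CC[C@]2(C)CC(=O)[C@@H](C(C)C)C[C@@H]2[C@]1(C)O | intermediate
32 | acetic anhydride | CC(=O)OC(C)=O | starting material
33 | CNP0322180.1 | C/C=C(/C)C(=O)O[C@@H]1CC[C@]2(C)CC(=O)[C@@H](C(C)C)C[C@@H]2[C@]1(C)OC(C)=O | target

Total step count: 15. Longest linear sequence: 15 steps (from 1 and 2 to 33).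

**Steps most likely to fail**

Step 4. The C7 methylene may migrate in place of C10, or the hindered C8 ketone may be enolised instead of attacked. The fallback builds ring B six-membered from the start. It sets out from ethyl vinyl ketone 2 and returns at ketal enone 13.
- Commercial 1,4-dioxaspiro[4.5]decan-8-one is methylated (LDA, MeI) to racemic 7-methyl-1,4-dioxaspiro[4.5]decan-8-one F1.
- Condensation with (R)-1-phenylethylamine gives the imine F2, whose more substituted enamine tautomer adds to 2 (deracemising Michael addition of a chiral imine).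
- Work-up with aqueous acetic acid gives (R)-7-methyl-7-(3-oxopentyl)-1,4-dioxaspiro[4.5]decan-8-one F3.
- NaOMe in MeOH closes ring A by aldol condensation to 13.

Step 11. Face or site control may be lost when the iodonium ion is opened, either by acetate entering from the β face or by elimination to an allylic iodide. The fallback replaces the one-flask cis-hydroxylation by epoxide opening and a redox inversion. It sets out from dienone 23 and returns at diol 28.
- mCPBA epoxidises the convex face to the 3β,4β-epoxide F4.
- Dilute HClO4 in aqueous THF opens it trans-diaxially at the tertiary C4 to the 3β,4α-diol F5.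
- Dess–Martin oxidation gives the 4α-hydroxy-3-ketone F6.
- NaBH4 in MeOH/CH2Cl2 at −78 °C reduces this saturated ketone from the β face, in the presence of the conjugated C8 enone, to the 3α,4α-diol F7.
- Hydrogenation over Pd/C in MeOH gives 28 together with its C7 epimer, and NaOMe converts the epimer into 28.

Step 15. Acylation of the axial tertiary alcohol may be sluggish, with angeloyl migration from O3 to O4 or loss of the C4 oxygen by ionisation. The fallback reverses the order of the two acylations. It sets out from diol 28 and returns at target 33.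
- MeC(OMe)3 with camphorsulfonic acid (cat.) gives the cyclic 3α,4α-orthoacetate F8.
- Aqueous acetic acid opens it, by the stereoelectronic preference of cyclic orthoesters for the axial ester, to the 4α-acetoxy-3α-ol F9.
- F9 is acylated at O3 with mixed anhydride 30 at the lowest workable temperature to give 33.

**Further compounds**
F1 | step 4 | 7-methyl-1,4-dioxaspiro[4.5]decan-8-one (racemic) | CC1CC2(OCCO2)CCC1=O
F2 | step 4 | imine of F1 and (R)-1-phenylethylamine | C[C@@H](N=C1CCC2(OCCO2)CC1C)c1ccccc1
F3 | step 4 | (R)-7-methyl-7-(3-oxopentyl)-1,4-dioxaspiro[4.5]decan-8-one | CCC(=O)CC[C@]1(C)CC2(OCCO2)CCC1=O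
F4 | step 11 | 3β,4β-epoxy-5βH-eudesm-7(11)-en-8-one | O1[C@H]2CC[C@]3(C)CC(=O)C(=C(C)C)C[C@@H]3[C@@]12C
F5 | step 11 | 3β,4α-dihydroxy-5βH-eudesm-7(11)-en-8-one | O[C@H]1CC[C@]2(C)CC(=O)C(=C(C)C)C[C@@H]2[C@]1(C)O
F6 | step 11 | 4α-hydroxy-5βH-eudesm-7(11)-ene-3,8-dione | O=C1CC[C@]2(C)CC(=O)C(=C(C)C)C[C@@H]2[C@]1(C)O
F7 | step 11 | 3α,4α-dihydroxy-5βH-eudesm-7(11)-en-8-one | O[C@@H]1CC[C@]2(C)CC(=O)C(=C(C)C)C[C@@H]2[C@]1(C)O
F8 | step 15 | cyclic 3α,4α-(1-methoxyethylidene) orthoacetate of 28 | O1[C@@H]2CC[C@]3(C)CC(=O)[C@@H](C(C)C)C[C@@H]3[C@]2(C)OC1(C)OC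
F9 | step 15 | 4α-acetoxy-3α-hydroxy-5βH-eudesman-8-one | O[C@@H]1CC[C@]2(C)CC(=O)[C@@H](C(C)C)C[C@@H]2[C@]1(C)OC(C)=O
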